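## Retrosynthetic overview

1. Feature: the 3-hydroxy-3-methylglutaryl (HMG) half-ester on O8', the CH2O carbon on quaternary C6' of the cyclohex-2-enone ring C1'–C6'. HMG C3 (C–OH, CH3, two CH2C(=O) arms) is a stereocentre only because one arm is esterified to O8', and (R)-citramalic acid holds this carbinol with two arms that already differ.
2. Key disconnections: the O8'–C(=O) ester bond and the HMG C2–C3 bond. Both form in one operation when citramalate diazoketone 23 undergoes Wolff rearrangement and core alcohol 16 captures the ketene.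
3. Core 16: C6' is set by palladium-catalysed decarboxylative asymmetric allylation, the allyl group then being cut down to C8'H2OH. C1' is set by chelation-controlled addition of the acetylide of (Z)-3-methylpent-2-en-4-yn-1-ol, followed by alkyne to E-alkene reduction and oxidation of side-chain C1 to the allyl ester.
4. Ring order: the only carbocycle (C1'–C6') comes from the benzene ring of 2,6-dimethylphenol by oxidative dearomatisation in step 1, together with its protecting dioxolane. No ring is formed afterwards and the key step closes none. The end game is acid (dioxolane, silyl ether), then zerovalent palladium (both allyl esters).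

Key step: step 18

Remark: the target is read as (1'R,6'S) in the ring, 2Z,4E in the side chain and 3R in the HMG unit, with C8'H2O on the same ring face as the dienoate chain and the C6' methyl (C9') on the face of the C1' hydroxyl.

Remark: C4' is carried as the ethylene ketal, because a ketal next to a free C8' hydroxyl must survive buffered chlorite and chromatography; 1 M HCl removes it at the end.

Remark: (S)-t-BuPHOX is assumed to give the C6' configuration shown, by analogy with 2-methylcyclohexanone-type enol carbonates. Its antipode is used if the sense proves opposite, and ketone 8 is recrystallised if the enantiomeric purity needs raising.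

## Route

Step 1
Reactants: 1 2,6-dimethylphenol
Product: 2 7,9-dimethyl-1,4-dioxaspiro[4.5]deca-6,9-dien-8-one
Conditions: PhI(OAc)2 (2.2 equiv), HOCH2CH2OH/CH2Cl2, 0 °C → rt
Reagents that add atoms: ethane-1,2-diol OCCO
Why: Two successive two-electron oxidative dearomatisations by the hypervalent iodine reagent first place the glycol on the free para carbon and then close the spiro dioxolane, which gives the symmetric quinone monoketal.

Step 2
Reactants: 2 7,9-dimethyl-1,4-dioxaspiro[4.5]deca-6,9-dien-8-one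
Product: 4 allyl 7,9-dimethyl-1,4-dioxaspiro[4.5]deca-6,8-dien-8-yl carbonate, via lithium dienolate 3 (not isolated)
Conditions: LiBH(s-Bu)3 (L-Selectride, 1.05 equiv), THF, −78 °C; then ClCO2CH2CH=CH2, −78 → 0 °C
Reagents that add atoms: allyl chloroformate C=CCOC(Cl)=O
Why: The bulky trialkylborohydride adds hydride 1,4 to the β-unsubstituted enone arm (the carbonyl is shielded by two α-methyl groups and both arms are equivalent), and the chloroformate acylates the tetrasubstituted enolate on oxygen (conjugate reduction with enolate trapping).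

Step 3
Reactants: 4 allyl 7,9-dimethyl-1,4-dioxaspiro[4.5]deca-6,8-dien-8-yl carbonate
Product: 5 (R)-9-allyl-7,9-dimethyl-1,4-dioxaspiro[4.5]dec-6-en-8-one
Conditions: Pd2(dba)3 (2.5 mol %), (S)-t-BuPHOX (6.25 mol %), THF, 25 °C
Reagents that add atoms: none
Why: In this decarboxylative asymmetric Tsuji allylation zerovalent palladium ionises the allyl carbonate, CO2 is lost, and the PHOX-bound allylpalladium enolate forms the C–C bond at C6', the only nucleophilic carbon of the cross-conjugated dienolate, so that the ligand sets the quaternary centre.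

Step 4
Reactants: 5 (R)-9-allyl-7,9-dimethyl-1,4-dioxaspiro[4.5]dec-6-en-8-one
Product: 6 (S)-7,9-dimethyl-9-[(E)-prop-1-en-1-yl]-1,4-dioxaspiro[4.5]dec-6-en-8-one
Conditions: RuHCl(CO)(PPh3)3 (5 mol %), toluene, 80 °C
Reagents that add atoms: none
Why: Ruthenium hydride addition and β-hydride elimination move the terminal alkene one position inward and no further, because the next carbon is quaternary (alkene isomerisation); the stereocentre is not touched and the alkene geometry is immaterial.

Step 5
Reactants: 6 (S)-7,9-dimethyl-9-[(E)-prop-1-en-1-yl]-1,4-dioxaspiro[4.5]dec-6-en-8-one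
Product: 7 (S)-7,9-dimethyl-8-oxo-1,4-dioxaspiro[4.5]dec-6-ene-9-carbaldehyde
Conditions: O3, CH2Cl2, −78 °C (Sudan Red 7B end point); PPh3, −78 °C → rt
Reagents that add atoms: ozone [O-][O+]=O
Why: Ozonolysis cleaves the electron-rich disubstituted propenyl alkene far faster than the electron-poor trisubstituted enone alkene, and the resulting β-keto aldehyde cannot enolise at the quaternary carbon.

Step 6
Reactants: 7 (S)-7,9-dimethyl-8-oxo-1,4-dioxaspiro[4.5]dec-6-ene-9-carbaldehyde
Product: 8 (S)-9-(hydroxymethyl)-7,9-dimethyl-1,4-dioxaspiro[4.5]dec-6-en-8-one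
Conditions: LiAlH(Ot-Bu)3 (1.1 equiv), THF, −78 °C; aq. KNaC4H4O6
Reagents that add atoms: none
Why: The hindered single-hydride reagent reduces the aldehyde much faster than the conjugated ketone flanked by a quaternary carbon and a methyl-bearing alkene (chemoselective carbonyl reduction), which gives C8'H2OH.

Step 7
Reactants: 8 (S)-9-(hydroxymethyl)-7,9-dimethyl-1,4-dioxaspiro[4.5]dec-6-en-8-one; 9 (Z)-3-methylpent-2-en-4-yn-1-ol
Product: 12 (8S,9S)-8-[(3Z)-5-hydroxy-3-methylpent-3-en-1-yn-1-yl]-9-(hydroxymethyl)-7,9-dimethyl-1,4-dioxaspiro[4.5]dec-6-en-8-ol, via dilithio enynol 10 (not isolated), via chloromagnesium alkoxide 11 (not isolated)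
Conditions: 9 (2.5 equiv), n-BuLi (5.0 equiv), THF, −78 → 0 °C; 8, t-BuMgCl (1.0 equiv), THF, −78 °C; combine, −78 → −20 °C; aq. NH4Cl
Reagents that add atoms: none
Why: In this acetylide 1,2-addition to a non-enolisable ketone the C8' magnesium alkoxide binds the carbonyl oxygen in a six-membered chelate that holds C8' pseudo-equatorial and the C9' methyl pseudo-axial, so the acetylide should enter axially on the face anti to that methyl, which sets C1' with its hydroxyl cis to the methyl and trans to C8'.

Step 8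
Reactants: 12 (8S,9S)-8-[(3Z)-5-hydroxy-3-methylpent-3-en-1-yn-1-yl]-9-(hydroxymethyl)-7,9-dimethyl-1,4-dioxaspiro[4.5]dec-6-en-8-ol
Product: 13 (8R,9S)-8-[(1E,3Z)-5-hydroxy-3-methylpenta-1,3-dien-1-yl]-9-(hydroxymethyl)-7,9-dimethyl-1,4-dioxaspiro[4.5]dec-6-en-8-ol
Conditions: NaAlH2(OCH2CH2OMe)2 (Red-Al, 4 equiv), THF, 0 °C → rt; aq. KNaC4H4O6
Reagents that add atoms: none
Why: The C1' alkoxyaluminate delivers hydride to the propargylic alkyne in a trans-hydroalumination and protonolysis gives the E alkene, while the Z trisubstituted alkene and both stereocentres stay as they are.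

Step 9
Reactants: 13 (8R,9S)-8-[(1E,3Z)-5-hydroxy-3-methylpenta-1,3-dien-1-yl]-9-(hydroxymethyl)-7,9-dimethyl-1,4-dioxaspiro[4.5]dec-6-en-8-ol
Product: 14 (2Z,4E)-5-[(8R,9S)-8-hydroxy-9-(hydroxymethyl)-7,9-dimethyl-1,4-dioxaspiro[4.5]dec-6-en-8-yl]-3-methylpenta-2,4-dienal
Conditions: MnO2 (activated, excess), CH2Cl2, rt, dark
Reagents that add atoms: none
Why: MnO2 oxidises only the allylic primary alcohol, not the neopentyl C8' or the tertiary C1' hydroxyl, and should leave the 2Z geometry intact (selective allylic oxidation).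

Step 10
Reactants: 14 (2Z,4E)-5-[(8R,9S)-8-hydroxy-9-(hydroxymethyl)-7,9-dimethyl-1,4-dioxaspiro[4.5]dec-6-en-8-yl]-3-methylpenta-2,4-dienal
Product: 15 (2Z,4E)-5-[(8R,9S)-8-hydroxy-9-(hydroxymethyl)-7,9-dimethyl-1,4-dioxaspiro[4.5]dec-6-en-8-yl]-3-methylpenta-2,4-dienoic acid
Conditions: NaClO2, NaH2PO4, 2-methylbut-2-ene, t-BuOH/H2O, 0 °C
Reagents that add atoms: sodium chlorite [Na+].[O-]Cl=O
Why: Pinnick oxidation converts the enal to the acid without touching the alkene geometry, the alkene scavenger removes HOCl, and the dioxolane tolerates the weakly acidic buffer.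

Step 11
Reactants: 15 (2Z,4E)-5-[(8R,9S)-8-hydroxy-9-(hydroxymethyl)-7,9-dimethyl-1,4-dioxaspiro[4.5]dec-6-en-8-yl]-3-methylpenta-2,4-dienoic acid
Product: 16 allyl (2Z,4E)-5-[(8R,9S)-8-hydroxy-9-(hydroxymethyl)-7,9-dimethyl-1,4-dioxaspiro[4.5]dec-6-en-8-yl]-3-methylpenta-2,4-dienoate (core alcohol)
Conditions: CH2=CHCH2Br (1.2 equiv), KHCO3, DMF, rt
Reagents that add atoms: allyl bromide C=CCBr
Why: Bicarbonate deprotonates only the carboxylic acid, whose carboxylate is alkylated by SN2, so both hydroxyls stay free.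

Step 12
Reactants: 17 (R)-citramalic acid
Product: 18 2-[(4R)-2,2,4-trimethyl-5-oxo-1,3-dioxolan-4-yl]acetic acid
Conditions: Me2C(OMe)2, TsOH·H2O (cat.), rt
Reagents that add atoms: 2,2-dimethoxypropane COC(C)(C)OC
Why: Acid-catalysed trans-acetalisation ties the α-hydroxy acid unit into a 1,3-dioxolan-4-one and leaves the CH2CO2H arm free, which differentiates the two carboxyls without involving the stereocentre.

Step 13
Reactants: 18 2-[(4R)-2,2,4-trimethyl-5-oxo-1,3-dioxolan-4-yl]acetic acid
Product: 19 allyl 2-[(4R)-2,2,4-trimethyl-5-oxo-1,3-dioxolan-4-yl]acetate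
Conditions: CH2=CHCH2Br (1.2 equiv), KHCO3, DMF, rt
Reagents that add atoms: allyl bromide C=CCBr
Why: SN2 alkylation of the carboxylate under weakly basic conditions leaves the dioxolanone closed.

Step 14
Reactants: 19 allyl 2-[(4R)-2,2,4-trimethyl-5-oxo-1,3-dioxolan-4-yl]acetate
Product: 20 (R)-4-(allyloxy)-2-hydroxy-2-methyl-4-oxobutanoic acid
Conditions: AcOH/H2O (4:1), 40 °C
Reagents that add atoms: none
Why: The acetal-type dioxolanone is hydrolysed by mild aqueous acid much faster than the allyl ester (the oxygen of water leaves in acetone), which frees the α-hydroxy acid.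

Step 15
Reactants: 20 (R)-4-(allyloxy)-2-hydroxy-2-methyl-4-oxobutanoic acid
Product: 21 triethylsilyl (R)-4-(allyloxy)-2-methyl-4-oxo-2-[(triethylsilyl)oxy]butanoate
Conditions: Et3SiOTf (2.3 equiv), 2,6-lutidine (3 equiv), CH2Cl2, −78 → 0 °C
Reagents that add atoms: triethylsilyl trifluoromethanesulfonate CC[Si](CC)(CC)OS(=O)(=O)C(F)(F)F
Why: The silyl triflate silylates both the hindered tertiary hydroxyl and the carboxylic acid, which gives silyl ether and silyl ester together.

Step 16
Reactants: 21 triethylsilyl (R)-4-(allyloxy)-2-methyl-4-oxo-2-[(triethylsilyl)oxy]butanoate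
Product: 22 allyl (R)-4-chloro-3-methyl-4-oxo-3-[(triethylsilyl)oxy]butanoate
Conditions: (COCl)2 (1.2 equiv), DMF (cat.), CH2Cl2, 0 °C → rt; concentrate, use crude
Reagents that add atoms: oxalyl chloride O=C(Cl)C(Cl)=O
Why: The Vilsmeier chloride converts the silyl ester directly into the acid chloride with loss of Et3SiCl, so no HCl reaches the tertiary silyl ether or the allyl ester (known silyl ester to acid chloride exchange).

Step 17
Reactants: 22 allyl (R)-4-chloro-3-methyl-4-oxo-3-[(triethylsilyl)oxy]butanoate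
Product: 23 allyl (R)-5-diazo-3-methyl-4-oxo-3-[(triethylsilyl)oxy]pentanoate
Conditions: CH2N2 (2.5 equiv), Et2O, 0 °C
Reagents that add atoms: diazomethane C=[N+]=[N-]
Why: The acid chloride acylates diazomethane (first stage of the Arndt–Eistert sequence) while a second equivalent takes up HCl, and with no α-hydrogen there is no ketene formation or epimerisation.

Step 18
Reactants: 16 allyl (2Z,4E)-5-[(8R,9S)-8-hydroxy-9-(hydroxymethyl)-7,9-dimethyl-1,4-dioxaspiro[4.5]dec-6-en-8-yl]-3-methylpenta-2,4-dienoate; 23 allyl (R)-5-diazo-3-methyl-4-oxo-3-[(triethylsilyl)oxy]pentanoate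
Product: 25 fully protected target (bis-allyl ester; C4' ethylene ketal; HMG O-triethylsilyl ether; 8R,9S ring; 3R HMG), via silyloxy ketene 24 (not isolated)
Conditions: 23 (2.0 equiv, added over 2 h), AgO2CPh (0.2 equiv), Et3N (3 equiv), THF, 25 → 45 °C, ultrasound, dark
Reagents that add atoms: none
Why: Monovalent silver (from AgO2CPh/Et3N) promotes loss of N2 from 23 and the concerted 1,2-shift of the fully substituted carbinol carbon to the diazo carbon, which gives ketene 24 and forms the HMG C2–C3 bond with retention at the migrating centre; the primary C8' hydroxyl of 16 then adds to the ketene carbonyl and the enol tautomerises to the ester, which forms the O8'–C(=O) bond. The closest known reaction type is the Arndt–Eistert homologation, that is the silver benzoate/triethylamine Wolff rearrangement of an α-diazoketone with capture of the ketene by an alcohol. No ring is closed. No new stereocentre is created: the (R) centre of citramalic acid is carried through by the stereoretentive shift, and it remains stereogenic in 25 only because the homologated arm, and not the CH2CO2-allyl arm, carries the core. The step needs acylation of the primary neopentyl C8' hydroxyl and not of the C1' hydroxyl, which is secured because the latter is tertiary, doubly allylic and flanked by two fully substituted carbons; the dioxolane keeps C4' from becoming an enone that O8' could attack, and the silyl ether keeps the HMG hydroxyl from closing a β-lactone on the ketene. Slow addition of 23 keeps the ketene concentration low against dimerisation, and exclusion of light protects the 2Z,4E dienoate.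

Step 19
Reactants: 25 fully protected target
Product: 26 allyl (2Z,4E)-5-[(1R,6S)-6-({[(3R)-5-(allyloxy)-3-hydroxy-3-methyl-5-oxopentanoyl]oxy}methyl)-1-hydroxy-2,6-dimethyl-4-oxocyclohex-2-en-1-yl]-3-methylpenta-2,4-dienoate
Conditions: 1 M aq. HCl/THF (1:4), 0 °C → rt
Reagents that add atoms: water O
Why: The allylic dioxolane is hydrolysed through its allyl-stabilised oxocarbenium ion and the triethylsilyl ether is protodesilylated, while the esters survive, and with O8' acylated the freed enone cannot suffer oxa-Michael addition.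

Step 20
Reactants: 26 allyl (2Z,4E)-5-[(1R,6S)-6-({[(3R)-5-(allyloxy)-3-hydroxy-3-methyl-5-oxopentanoyl]oxy}methyl)-1-hydroxy-2,6-dimethyl-4-oxocyclohex-2-en-1-yl]-3-methylpenta-2,4-dienoate
Product: 27 (2Z,4E)-5-[(1R,6S)-6-({[(3R)-4-carboxy-3-hydroxy-3-methylbutanoyl]oxy}methyl)-1-hydroxy-2,6-dimethyl-4-oxocyclohex-2-en-1-yl]-3-methylpenta-2,4-dienoic acid (CNP0183058.1)
Conditions: Pd(PPh3)4 (5 mol %), morpholine (6 equiv), THF, rt, dark; aq. KHSO4 work-up
Reagents that add atoms: none
Why: Zerovalent palladium ionises both allyl esters to π-allyl complexes that morpholine traps irreversibly (Tsuji–Trost deallylation), and these neutral conditions spare the 2Z,4E diene, both tertiary alcohols and the neopentyl ester.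

## Compound list

1 | 2,6-dimethylphenol | Cc1cccc(C)c1O | starting material
2 | 7,9-dimethyl-1,4-dioxaspiro[4.5]deca-6,9-dien-8-one | CC1=CC2(OCCO2)C=C(C)C1=O | intermediate
3 | lithium 7,9-dimethyl-1,4-dioxaspiro[4.5]deca-6,8-dien-8-olate | [Li+].[O-]C1=C(C)CC2(OCCO2)C=C1C | intermediate (not isolated)
4 | allyl 7,9-dimethyl-1,4-dioxaspiro[4.5]deca-6,8-dien-8-yl carbonate | C=CCOC(=O)OC1=C(C)CC2(OCCO2)C=C1C | intermediate
5 | (R)-9-allyl-7,9-dimethyl-1,4-dioxaspiro[4.5]dec-6-en-8-one | CC1=CC2(OCCO2)C[C@@](C)(CC=C)C1=O | intermediate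
6 | (S)-7,9-dimethyl-9-[(E)-prop-1-en-1-yl]-1,4-dioxaspiro[4.5]dec-6-en-8-one | CC1=CC2(OCCO2)C[C@@](C)(/C=C/C)C1=O | intermediate
7 | (S)-7,9-dimethyl-8-oxo-1,4-dioxaspiro[4.5]dec-6-ene-9-carbaldehyde | CC1=CC2(OCCO2)C[C@@](C)(C=O)C1=O | intermediate
8 | (S)-9-(hydroxymethyl)-7,9-dimethyl-1,4-dioxaspiro[4.5]dec-6-en-8-one | CC1=CC2(OCCO2)C[C@@](C)(CO)C1=O | intermediate
9 | (Z)-3-methylpent-2-en-4-yn-1-ol | C#C/C(C)=C\CO | starting material
10 | dilithio derivative of 9 (lithium alkoxide, lithium acetylide) | [Li+].[Li+].[C-]#C/C(C)=C\C[O-] | intermediate (not isolated)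
11 | chloromagnesium [(9S)-7,9-dimethyl-8-oxo-1,4-dioxaspiro[4.5]dec-6-en-9-yl]methanolate | CC1=CC2(OCCO2)C[C@@](C)(CO[Mg]Cl)C1=O | intermediate (not isolated)
12 | (8S,9S)-8-[(3Z)-5-hydroxy-3-methylpent-3-en-1-yn-1-yl]-9-(hydroxymethyl)-7,9-dimethyl-1,4-dioxaspiro[4.5]dec-6-en-8-ol | CC1=CC2(OCCO2)C[C@@](C)(CO)[C@@]1(O)C#C/C(C)=C\CO | intermediate
13 | (8R,9S)-8-[(1E,3Z)-5-hydroxy-3-methylpenta-1,3-dien-1-yl]-9-(hydroxymethyl)-7,9-dimethyl-1,4-dioxaspiro[4.5]dec-6-en-8-ol | CC1=CC2(OCCO2)C[C@@](C)(CO)[C@@]1(O)/C=C/C(C)=C\CO | intermediate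
14 | (2Z,4E)-5-[(8R,9S)-8-hydroxy-9-(hydroxymethyl)-7,9-dimethyl-1,4-dioxaspiro[4.5]dec-6-en-8-yl]-3-methylpenta-2,4-dienal | CC1=CC2(OCCO2)C[C@@](C)(CO)[C@@]1(O)/C=C/C(C)=C\C=O | intermediate
15 | (2Z,4E)-5-[(8R,9S)-8-hydroxy-9-(hydroxymethyl)-7,9-dimethyl-1,4-dioxaspiro[4.5]dec-6-en-8-yl]-3-methylpenta-2,4-dienoic acid | CC1=CC2(OCCO2)C[C@@](C)(CO)[C@@]1(O)/C=C/C(C)=C\C(=O)O | intermediate
16 | allyl (2Z,4E)-5-[(8R,9S)-8-hydroxy-9-(hydroxymethyl)-7,9-dimethyl-1,4-dioxaspiro[4.5]dec-6-en-8-yl]-3-methylpenta-2,4-dienoate (core alcohol) | CC1=CC2(OCCO2)C[C@@](C)(CO)[C@@]1(O)/C=C/C(C)=C\C(=O)OCC=C | intermediate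
17 | (R)-citramalic acid, (R)-2-hydroxy-2-methylbutanedioic acid | C[C@@](O)(CC(=O)O)C(=O)O | starting material
18 | 2-[(4R)-2,2,4-trimethyl-5-oxo-1,3-dioxolan-4-yl]acetic acid | C[C@]1(CC(=O)O)OC(C)(C)OC1=O | intermediate
19 | allyl 2-[(4R)-2,2,4-trimethyl-5-oxo-1,3-dioxolan-4-yl]acetate | C[C@]1(CC(=O)OCC=C)OC(C)(C)OC1=O | intermediate
20 | (R)-4-(allyloxy)-2-hydroxy-2-methyl-4-oxobutanoic acid | C=CCOC(=O)C[C@@](C)(O)C(=O)O | intermediate
21 | triethylsilyl (R)-4-(allyloxy)-2-methyl-4-oxo-2-[(triethylsilyl)oxy]butanoate | C=CCOC(=O)C[C@@](C)(O[Si](CC)(CC)CC)C(=O)O[Si](CC)(CC)CC | intermediate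
22 | allyl (R)-4-chloro-3-methyl-4-oxo-3-[(triethylsilyl)oxy]butanoate | C=CCOC(=O)C[C@@](C)(O[Si](CC)(CC)CC)C(Cl)=O | intermediate
23 | allyl (R)-5-diazo-3-methyl-4-oxo-3-[(triethylsilyl)oxy]pentanoate | C=CCOC(=O)C[C@@](C)(O[Si](CC)(CC)CC)C(=O)C=[N+]=[N-] | intermediate
24 | allyl (R)-3-methyl-5-oxo-3-[(triethylsilyl)oxy]pent-4-enoate (ketene) | C=CCOC(=O)C[C@@](C)(O[Si](CC)(CC)CC)C=C=O | intermediate (not isolated)
25 | allyl (2Z,4E)-5-[(8R,9S)-9-({[(3R)-5-(allyloxy)-3-methyl-5-oxo-3-[(triethylsilyl)oxy]pentanoyl]oxy}methyl)-8-hydroxy-7,9-dimethyl-1,4-dioxaspiro[4.5]dec-6-en-8-yl]-3-methylpenta-2,4-dienoate (fully protected target) | CC1=CC2(OCCO2)C[C@@](C)(COC(=O)C[C@](C)(O[Si](CC)(CC)CC)CC(=O)OCC=C)[C@@]1(O)/C=C/C(C)=C\C(=O)OCC=C | intermediate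
26 | allyl (2Z,4E)-5-[(1R,6S)-6-({[(3R)-5-(allyloxy)-3-hydroxy-3-methyl-5-oxopentanoyl]oxy}methyl)-1-hydroxy-2,6-dimethyl-4-oxocyclohex-2-en-1-yl]-3-methylpenta-2,4-dienoate | CC1=CC(=O)C[C@@](C)(COC(=O)C[C@](C)(O)CC(=O)OCC=C)[C@@]1(O)/C=C/C(C)=C\C(=O)OCC=C | intermediate
27 | (2Z,4E)-5-[(1R,6S)-6-({[(3R)-4-carboxy-3-hydroxy-3-methylbutanoyl]oxy}methyl)-1-hydroxy-2,6-dimethyl-4-oxocyclohex-2-en-1-yl]-3-methylpenta-2,4-dienoic acid (CNP0183058.1) | CC1=CC(=O)C[C@@](C)(COC(=O)C[C@](C)(O)CC(=O)O)[C@@]1(O)/C=C/C(C)=C\C(=O)O | target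

## Step count and risks

Total step count: 20 (core 11, citramalate fragment 6, key step 1, end game 2).
Longest linear sequence: 14 steps (steps 1–11, then 18–20, from 2,6-dimethylphenol).

The three steps most likely to fail:

Step 18 (key step). Silver-promoted loss of nitrogen may be sluggish at a diazoketone that sits on a fully substituted carbon, and the ketene may oligomerise faster than the hindered neopentyl C8' hydroxyl captures it, so that the core alcohol is recovered unacylated. The fallback separates rearrangement from acylation and sets out from 23. Photochemical Wolff rearrangement of 23 in THF/water (medium-pressure mercury lamp, Pyrex), which is possible here because no light-sensitive dienoate is present, should give (S)-5-(allyloxy)-3-methyl-5-oxo-3-[(triethylsilyl)oxy]pentanoic acid F1. This acid is activated with 2,4,6-trichlorobenzoyl chloride and Et3N in THF, and the mixed anhydride is then combined with core alcohol 16 and DMAP in toluene (Yamaguchi esterification). The fallback comes back to the route at 25.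

Step 7. Facial selectivity may be poor if solvated cations do not hold the chelate, and the alkoxide may lose formaldehyde by retro-aldol cleavage. The fallback replaces the anionic alkoxide by a neutral ether chelate and sets out from 8. Treatment with 4-methoxybenzyl 2,2,2-trichloroacetimidate and catalytic La(OTf)3 in toluene should give (S)-9-{[(4-methoxybenzyl)oxy]methyl}-7,9-dimethyl-1,4-dioxaspiro[4.5]dec-6-en-8-one F2. F2 is pre-complexed with MgBr2·OEt2 in CH2Cl2 at −78 °C and treated with the bis(bromomagnesium) derivative of 9 (from EtMgBr). This should give (8S,9S)-8-[(3Z)-5-hydroxy-3-methylpent-3-en-1-yn-1-yl]-9-{[(4-methoxybenzyl)oxy]methyl}-7,9-dimethyl-1,4-dioxaspiro[4.5]dec-6-en-8-ol F3 through the bidentate ether–carbonyl magnesium chelate. DDQ in CH2Cl2/pH 7 buffer removes the benzyl ether, and the fallback comes back to the route at 12.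

Step 2. The borohydride may reduce the dienone carbonyl 1,2 instead of 1,4, and the boron-containing enolate may be acylated on carbon. The fallback replaces the ionic hydride by a transition-metal hydrosilylation and sets out from 2. RhCl(PPh3)3 (1 mol %) and Et3SiH in benzene at 50 °C should give the 1,4-adduct triethyl[(7,9-dimethyl-1,4-dioxaspiro[4.5]deca-6,8-dien-8-yl)oxy]silane F4. MeLi in THF at 0 °C then liberates the borane-free lithium enolate 3, and allyl chloroformate brings the fallback back to the route at 4.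

## Further compounds

F1 | step 18 | (S)-5-(allyloxy)-3-methyl-5-oxo-3-[(triethylsilyl)oxy]pentanoic acid | OC(=O)C[C@](C)(O[Si](CC)(CC)CC)CC(=O)OCC=C
F2 | step 7 | (S)-9-{[(4-methoxybenzyl)oxy]methyl}-7,9-dimethyl-1,4-dioxaspiro[4.5]dec-6-en-8-one | CC1=CC2(OCCO2)C[C@@](C)(COCc3ccc(OC)cc3)C1=O
F3 | step 7 | (8S,9S)-8-[(3Z)-5-hydroxy-3-methylpent-3-en-1-yn-1-yl]-9-{[(4-methoxybenzyl)oxy]methyl}-7,9-dimethyl-1,4-dioxaspiro[4.5]dec-6-en-8-ol | CC1=CC2(OCCO2)C[C@@](C)(COCc3ccc(OC)cc3)[C@@]1(O)C#C/C(C)=C\CO
F4 | step 2 | triethyl[(7,9-dimethyl-1,4-dioxaspiro[4.5]deca-6,8-dien-8-yl)oxy]silane | CC[Si](CC)(CC)OC1=C(C)CC2(OCCO2)C=C1C
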